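**Retrosynthetic overview**

1. Target 18 comes from bis-flavanone 15 by removing both C4 carbonyl oxygens (NaBH4, then Et3SiH/CF3CO2H) and hydrogenolysing the two benzyl ethers last.
2. The strategy rests on this feature: each stereocentre is C2 of a dihydropyran ring, bonded to the ring oxygen O1, carrying phenyl and lying beta to C4. At the chromone oxidation level that carbon is the beta terminus of the O1–C2=C3–C4=O enone, so both C2–phenyl bonds are cut back to phenylboronic acid 14 and bis-chromone 13 (twofold enantioselective rhodium/diene 1,4-addition).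
3. The unsymmetrical C8–CH2–C6 bridge of 13 is cut at both aryl–CH2 bonds. Diborylmethane 11 is coupled first with 8-iodochromone 6 and then with 6-iodochromone 10, because a formaldehyde condensation would not tell C8 from C6.
4. Each iodine is placed ortho to the one free, chelated phenol of its precursor: the 2'-OH of acetophenone 2 (this carbon becomes C8) and the 5-OH of chromone 8 (C6).
5. Ring order: the pyranone of the C8-linked unit is closed in step 3 from an enaminone, and the other pyranone is bought in with 5,7-dihydroxychromone 7. No ring is formed later; both pyranones are only saturated in steps 9–11.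

Key step: step 9

Remark: 5,7-dihydroxychromone 7 is taken as a catalogue compound.
Remark: the (S,S) antipode of the diene is assigned to the 2S series by carrying the facial sense this ligand class shows with cyclic enones over to the chromone; the antipode is exchanged should a trial run on a monomeric chromone indicate the opposite sense.

**Route**

Step 1
Reactants: 1 2',4'-dihydroxy-6'-methoxyacetophenone
Product: 2 4'-(benzyloxy)-2'-hydroxy-6'-methoxyacetophenone
Conditions: BnBr (1.05 equiv), K2CO3 (1.1 equiv), acetone, reflux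
Reagents that add atoms: benzyl bromide, BrCc1ccccc1
Why: Williamson etherification should take the para hydroxyl, which is the more acidic and unchelated one, while the 2'-OH stays locked in its hydrogen bond to the acetyl carbonyl.

Step 2
Reactants: 2 4'-(benzyloxy)-2'-hydroxy-6'-methoxyacetophenone
Product: 3 4'-(benzyloxy)-2'-hydroxy-3'-iodo-6'-methoxyacetophenone
Conditions: PhCH2NMe3·ICl2 (1.05 equiv), CaCO3, CH2Cl2/MeOH, rt
Reagents that add atoms: benzyltrimethylammonium dichloroiodate, C[N+](C)(C)Cc1ccccc1.Cl[I-]Cl
Why: Electrophilic aromatic iodination of a chelated 2'-hydroxy-4',6'-dialkoxyacetophenone is expected at C3', the position ortho to the free phenol, and this carbon later becomes C8 of the chromone.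

Step 3
Reactants: 3 4'-(benzyloxy)-2'-hydroxy-3'-iodo-6'-methoxyacetophenone; 4 N,N-dimethylformamide dimethyl acetal
Product: 6 7-(benzyloxy)-8-iodo-5-methoxy-4H-chromen-4-one, via enaminone 5 (not isolated)
Conditions: 4 (3 equiv), toluene, 95 °C; then conc. HCl, CH2Cl2, rt
Reagents that add atoms: none
Why: Condensation of the methyl ketone with the amide acetal gives the beta-dimethylamino enone, and acid-promoted addition–elimination by the 2'-hydroxyl (6-endo attack, loss of dimethylamine) closes the pyranone in the standard enaminone chromone synthesis.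

Step 4
Reactants: 7 5,7-dihydroxy-4H-chromen-4-one
Product: 8 7-(benzyloxy)-5-hydroxy-4H-chromen-4-one
Conditions: BnBr (1.05 equiv), K2CO3 (1.1 equiv), acetone, reflux
Reagents that add atoms: benzyl bromide, BrCc1ccccc1
Why: Williamson etherification should be selective for the 7-OH because the 5-OH is hydrogen-bonded to the C4 carbonyl and far less nucleophilic.

Step 5
Reactants: 8 7-(benzyloxy)-5-hydroxy-4H-chromen-4-one
Product: 9 7-(benzyloxy)-5-hydroxy-6-iodo-4H-chromen-4-one
Conditions: PhCH2NMe3·ICl2 (1.05 equiv), CaCO3, CH2Cl2/MeOH, rt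
Reagents that add atoms: benzyltrimethylammonium dichloroiodate, C[N+](C)(C)Cc1ccccc1.Cl[I-]Cl
Why: Electrophilic iodination of a 5-hydroxy-7-alkoxy benzopyranone is expected at C6, the position ortho to the only free phenol, as is known for the corresponding flavones.

Step 6
Reactants: 9 7-(benzyloxy)-5-hydroxy-6-iodo-4H-chromen-4-one
Product: 10 7-(benzyloxy)-6-iodo-5-methoxy-4H-chromen-4-one
Conditions: MeI (5 equiv), K2CO3 (3 equiv), DMF, 45 °C
Reagents that add atoms: iodomethane, CI
Why: Williamson O-methylation under forcing conditions should cap the hindered, chelated 5-phenol, which installs the 5-OMe of this unit and removes the acidic proton before the metal-catalysed steps.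

Step 7
Reactants: 6 7-(benzyloxy)-8-iodo-5-methoxy-4H-chromen-4-one; 11 2,2'-methylenebis(4,4,5,5-tetramethyl-1,3,2-dioxaborolane)
Product: 12 7-(benzyloxy)-5-methoxy-8-[(4,4,5,5-tetramethyl-1,3,2-dioxaborolan-2-yl)methyl]-4H-chromen-4-one
Conditions: 11 (1.5 equiv), Pd[P(t-Bu)3]2 (5 mol %), 8 M aq KOH (2 equiv), 1,4-dioxane, rt; dil. HCl quench
Reagents that add atoms: none
Why: This is a chemoselective Suzuki–Miyaura mono-coupling of a geminal diborylmethane, in which hydroxide activates one boron of 11 (the borate is stabilised by the neighbouring boron) so that transmetalation runs at room temperature while the benzylboronate formed is not activated and is retained.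

Step 8
Reactants: 12 7-(benzyloxy)-5-methoxy-8-[(pinacolboryl)methyl]-4H-chromen-4-one; 10 7-(benzyloxy)-6-iodo-5-methoxy-4H-chromen-4-one
Product: 13 7-(benzyloxy)-8-{[7-(benzyloxy)-5-methoxy-4-oxo-4H-chromen-6-yl]methyl}-5-methoxy-4H-chromen-4-one
Conditions: Pd(OAc)2 (5 mol %), SPhos (10 mol %), K3PO4 (3 equiv), toluene/H2O (10:1), 70 °C
Reagents that add atoms: none
Why: A C(sp3)–C(sp2) Suzuki–Miyaura coupling of the primary benzylboronate with the aryl iodide under a bulky biarylphosphine should join C8 of one chromone through CH2 to C6 of the other, the connectivity being fixed by the positions of the two iodines.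

Step 9
Reactants: 13 methylene-bridged bis(7-benzyloxy-5-methoxychromone); 14 phenylboronic acid
Product: 15 (2S)-7-(benzyloxy)-8-{[(2S)-7-(benzyloxy)-5-methoxy-4-oxo-2-phenyl-3,4-dihydro-2H-chromen-6-yl]methyl}-5-methoxy-2-phenyl-2,3-dihydro-4H-chromen-4-one
Conditions: 14 (6 equiv), [RhCl(C2H4)2]2 (2.5 mol % per chromone), (S,S)-Ph-bod* [(1S,4S)-2,5-diphenylbicyclo[2.2.2]octa-2,5-diene, 5.5 mol % per chromone], aq KOH (0.3 equiv), toluene/H2O, 40 °C; pH 7 buffer work-up
Reagents that add atoms: none
Why: Hydroxide converts the chloride precatalyst into a diene-bound monovalent rhodium hydroxide, phenyl is transferred to it from boron, and the phenylrhodium species inserts the C2=C3 bond of a chromone so that phenyl ends on C2; water then protonates the oxa-pi-allyl rhodium enolate, which frees the flavanone and restores the rhodium hydroxide, and the cycle repeats on the second chromone. The closest known reaction type is the Hayashi–Miyaura rhodium/chiral diene 1,4-addition of arylboronic acids to chromones giving flavanones, used here twice in one flask. No ring is closed: both pyranones are already present and are only changed from flat enones into saturated O1–C2 rings. Each of the two new stereocentres (C2 of either unit) is set by the chiral diene, which shields one enantioface of the bound enone; because the methylene bridge keeps the two chromones apart, the two additions are independent, catalyst-controlled events, and stereochemical errors end up in separable diastereomers. The step needs 1,4- instead of 1,2-addition and needs the flavanones to survive without retro-oxa-Michael ring opening; the soft arylrhodium nucleophile and the unsubstituted C2 should secure the first, and the capped 5- and 7-oxygens (no free phenol), the sub-stoichiometric base and the buffered work-up should secure the second.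

Step 10
Reactants: 15 (2S,2''S)-bis-flavanone dibenzyl ether
Product: 16 (2S)-7-(benzyloxy)-8-{[(2S)-7-(benzyloxy)-4-hydroxy-5-methoxy-2-phenyl-3,4-dihydro-2H-chromen-6-yl]methyl}-5-methoxy-2-phenyl-3,4-dihydro-2H-chromen-4-ol (C4 epimers at both carbinols)
Conditions: NaBH4 (6 equiv), THF/MeOH, 0 °C to rt
Reagents that add atoms: none
Why: Borohydride reduction of the two aryl ketones under near-neutral, cold conditions should give the flavan-4-ols without opening the heterocycle, and the configuration at C4 is irrelevant because these centres are removed in step 11.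

Step 11
Reactants: 16 (2S,2''S)-bis-flavan-4-ol dibenzyl ether
Product: 17 (2S)-7-(benzyloxy)-8-{[(2S)-7-(benzyloxy)-5-methoxy-2-phenyl-3,4-dihydro-2H-chromen-6-yl]methyl}-5-methoxy-2-phenyl-3,4-dihydro-2H-chromene
Conditions: Et3SiH (10 equiv), CF3CO2H (10 equiv), CH2Cl2 (high dilution), −20 to 0 °C
Reagents that add atoms: none
Why: Ionic hydrogenation should ionise each C4 alcohol to a benzylic cation stabilised by the three ring oxygens and trap it by hydride transfer from the silane, leaving the C2 stereocentres untouched because they are not part of the cation.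

Step 12
Reactants: 17 (2S,2''S)-bis-flavan dibenzyl ether
Product: 18 (2S)-8-{[(2S)-7-hydroxy-5-methoxy-2-phenyl-3,4-dihydro-2H-chromen-6-yl]methyl}-5-methoxy-2-phenyl-3,4-dihydro-2H-chromen-7-ol (CNP0178097.1)
Conditions: H2 (1 atm), 10 % Pd/C, EtOAc/MeOH, rt, stopped at two equivalents of uptake
Reagents that add atoms: none
Why: Catalytic hydrogenolysis should cleave the two primary aryl benzyl ethers much faster than the cyclic secondary C2–O1 ether under neutral conditions at atmospheric pressure, so both phenols are freed without ring opening or loss of configuration.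

**Compound list**

1 | 2',4'-dihydroxy-6'-methoxyacetophenone | CC(=O)c1c(O)cc(O)cc1OC | starting material
2 | 4'-(benzyloxy)-2'-hydroxy-6'-methoxyacetophenone | CC(=O)c1c(O)cc(OCc2ccccc2)cc1OC | intermediate
3 | 4'-(benzyloxy)-2'-hydroxy-3'-iodo-6'-methoxyacetophenone | CC(=O)c1c(O)c(I)c(OCc2ccccc2)cc1OC | intermediate
4 | N,N-dimethylformamide dimethyl acetal | COC(OC)N(C)C | starting material
5 | (2E)-1-[4-(benzyloxy)-2-hydroxy-3-iodo-6-methoxyphenyl]-3-(dimethylamino)prop-2-en-1-one (enaminone) | COc1cc(OCc2ccccc2)c(I)c(O)c1C(=O)/C=C/N(C)C | intermediate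
6 | 7-(benzyloxy)-8-iodo-5-methoxy-4H-chromen-4-one | COc1cc(OCc2ccccc2)c(I)c2c1C(=O)C=CO2 | intermediate
7 | 5,7-dihydroxy-4H-chromen-4-one | Oc1cc(O)c2c(c1)OC=CC2=O | starting material
8 | 7-(benzyloxy)-5-hydroxy-4H-chromen-4-one | Oc1cc(OCc2ccccc2)cc2c1C(=O)C=CO2 | intermediate
9 | 7-(benzyloxy)-5-hydroxy-6-iodo-4H-chromen-4-one | Oc1c(I)c(OCc2ccccc2)cc2c1C(=O)C=CO2 | intermediate
10 | 7-(benzyloxy)-6-iodo-5-methoxy-4H-chromen-4-one | COc1c(I)c(OCc2ccccc2)cc2c1C(=O)C=CO2 | intermediate
11 | 2,2'-methylenebis(4,4,5,5-tetramethyl-1,3,2-dioxaborolane) | CC1(C)OB(CB2OC(C)(C)C(C)(C)O2)OC1(C)C | starting material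
12 | 7-(benzyloxy)-5-methoxy-8-[(4,4,5,5-tetramethyl-1,3,2-dioxaborolan-2-yl)methyl]-4H-chromen-4-one | COc1cc(OCc2ccccc2)c(CB2OC(C)(C)C(C)(C)O2)c2c1C(=O)C=CO2 | intermediate
13 | 7-(benzyloxy)-8-{[7-(benzyloxy)-5-methoxy-4-oxo-4H-chromen-6-yl]methyl}-5-methoxy-4H-chromen-4-one | COc1cc(OCc2ccccc2)c(Cc2c(OCc3ccccc3)cc3c(c2OC)C(=O)C=CO3)c2c1C(=O)C=CO2 | intermediate
14 | phenylboronic acid | OB(O)c1ccccc1 | starting material
15 | (2S,2''S)-bis-flavanone dibenzyl ether (C8–CH2–C6'' bridged) | COc1cc(OCc2ccccc2)c(Cc2c(OCc3ccccc3)cc3c(c2OC)C(=O)C[C@@H](c2ccccc2)O3)c2c1C(=O)C[C@@H](c1ccccc1)O2 | intermediate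
16 | (2S,2''S)-bis-flavan-4-ol dibenzyl ether, C4 epimers | COc1cc(OCc2ccccc2)c(Cc2c(OCc3ccccc3)cc3c(c2OC)C(O)C[C@@H](c2ccccc2)O3)c2c1C(O)C[C@@H](c1ccccc1)O2 | intermediate
17 | (2S,2''S)-bis-flavan dibenzyl ether | COc1cc(OCc2ccccc2)c(Cc2c(OCc3ccccc3)cc3c(c2OC)CC[C@@H](c2ccccc2)O3)c2c1CC[C@@H](c1ccccc1)O2 | intermediate
18 | (2S)-8-{[(2S)-7-hydroxy-5-methoxy-2-phenyl-3,4-dihydro-2H-chromen-6-yl]methyl}-5-methoxy-2-phenyl-3,4-dihydro-2H-chromen-7-ol | COc1cc(O)c(Cc2c(O)cc3c(c2OC)CC[C@@H](c2ccccc2)O3)c2c1CC[C@@H](c1ccccc1)O2 | target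

**Step count**

Total: 12 steps. Longest linear sequence: 9 steps (steps 1, 2, 3, 7, 8, 9, 10, 11, 12).

**Steps most likely to fail**

Step 9. The second addition may stall on the electron-rich 5-alkoxychromones while the boronic acid is lost to protodeboronation, and enantiopurity may erode by base-induced retro-oxa-Michael opening and reclosure of the flavanones. The fallback sets out from 13 and returns at 16. Both C2 positions of 13 are arylated oxidatively with phenylboronic acid 14 under Pd(OCOCF3)2 catalysis with benzoquinone as oxidant, which should give 7-(benzyloxy)-8-{[7-(benzyloxy)-5-methoxy-4-oxo-2-phenyl-4H-chromen-6-yl]methyl}-5-methoxy-2-phenyl-4H-chromen-4-one F1, the bis-flavone. F1 is then hydrogenated enantioselectively with a chiral ruthenium N-heterocyclic carbene catalyst (Ru(cod)(2-methylallyl)2, chiral SINpEt·HBF4, KOt-Bu, H2 under pressure), the carbene antipode being chosen for the 2S series. This reduces C2=C3 and C4=O of each unit and should deliver the bis-flavan-4-ol 16 directly.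

Step 8. Transmetalation of the doubly ortho-flanked benzylboronate may be slow, so that protodeboronation and base-induced opening of the pyranones take over. The fallback sets out from 10 and 3 and returns at 13, and it uses the two iodines as blocking groups instead of coupling handles. Chromone 10 is chloromethylated at C8, its only free benzenoid position (chloromethyl methyl ether, ZnCl2, CH2Cl2), to give 7-(benzyloxy)-8-(chloromethyl)-6-iodo-5-methoxy-4H-chromen-4-one F2. F2 alkylates iodoacetophenone 3 at C5', its only free ring position, in a ZnCl2-promoted Friedel–Crafts benzylation to give 8-{[5-acetyl-2-(benzyloxy)-4-hydroxy-3-iodo-6-methoxyphenyl]methyl}-7-(benzyloxy)-6-iodo-5-methoxy-4H-chromen-4-one F3. Both iodines are removed by transfer hydrogenolysis (Pd(PPh3)4, HCO2Na, DMF, 80 °C) to give 8-{[3-acetyl-6-(benzyloxy)-4-hydroxy-2-methoxyphenyl]methyl}-7-(benzyloxy)-5-methoxy-4H-chromen-4-one F4. Treatment with acetal 4 gives 7-(benzyloxy)-8-({6-(benzyloxy)-3-[(2E)-3-(dimethylamino)prop-2-enoyl]-4-hydroxy-2-methoxyphenyl}methyl)-5-methoxy-4H-chromen-4-one F5, the enaminone, and HCl in CH2Cl2 closes the second pyranone to give 13.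

Step 11. The highly stabilised C4 cations may be captured by the electron-rich benzenoid ring of another molecule (oligomerisation) faster than by the silane, and the acid may strip benzyl groups. The fallback sets out from 16 and returns at 17 by a radical instead of a cationic deoxygenation. Both C4 hydroxyls of 16 are acylated with 1,1'-thiocarbonyldiimidazole (DMAP, THF, reflux) to give the O,O'-bis(imidazole-1-carbothioate) of the bis-flavan-4-ol F6. F6 is reduced with Bu3SnH and AIBN in toluene at 90 °C (Barton–McCombie deoxygenation), the benzylic C4 radicals taking up hydrogen from the stannane, to give 17.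

**Further compounds**

F1 | step 9 | 7-(benzyloxy)-8-{[7-(benzyloxy)-5-methoxy-4-oxo-2-phenyl-4H-chromen-6-yl]methyl}-5-methoxy-2-phenyl-4H-chromen-4-one | COc1cc(OCc2ccccc2)c(Cc2c(OCc3ccccc3)cc3c(c2OC)C(=O)C=C(c2ccccc2)O3)c2c1C(=O)C=C(c1ccccc1)O2
F2 | step 8 | 7-(benzyloxy)-8-(chloromethyl)-6-iodo-5-methoxy-4H-chromen-4-one | COc1c(I)c(OCc2ccccc2)c(CCl)c2c1C(=O)C=CO2
F3 | step 8 | 8-{[5-acetyl-2-(benzyloxy)-4-hydroxy-3-iodo-6-methoxyphenyl]methyl}-7-(benzyloxy)-6-iodo-5-methoxy-4H-chromen-4-one | COc1c(I)c(OCc2ccccc2)c(Cc2c(OCc3ccccc3)c(I)c(O)c(C(C)=O)c2OC)c2c1C(=O)C=CO2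
F4 | step 8 | 8-{[3-acetyl-6-(benzyloxy)-4-hydroxy-2-methoxyphenyl]methyl}-7-(benzyloxy)-5-methoxy-4H-chromen-4-one | COc1cc(OCc2ccccc2)c(Cc2c(OCc3ccccc3)cc(O)c(C(C)=O)c2OC)c2c1C(=O)C=CO2
F5 | step 8 | 7-(benzyloxy)-8-({6-(benzyloxy)-3-[(2E)-3-(dimethylamino)prop-2-enoyl]-4-hydroxy-2-methoxyphenyl}methyl)-5-methoxy-4H-chromen-4-one | COc1cc(OCc2ccccc2)c(Cc2c(OCc3ccccc3)cc(O)c(C(=O)/C=C/N(C)C)c2OC)c2c1C(=O)C=CO2
F6 | step 11 | O,O'-bis(1H-imidazole-1-carbothioate) of the (2S,2''S)-bis-flavan-4-ol dibenzyl ether | COc1cc(OCc2ccccc2)c(Cc2c(OCc3ccccc3)cc3c(c2OC)C(OC(=S)n4ccnc4)C[C@@H](c2ccccc2)O3)c2c1C(OC(=S)n1ccnc1)C[C@@H](c1ccccc1)O2
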